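The ring-fusion bond C4a–C8a of the decalin carries the whole plan (decalin numbering: C-2 ether carbon, C-7 side-chain carbon). The carbon with the quaternary methyl (C-4a) and the one with the trans hydrogen (C-8a) are traced back to the two ends of a tetrasubstituted alkene, which Birch reduction of a tetralin supplies. One hydroxyl-directed methylene transfer across that alkene closes the cyclopropane (bonds C4a–CH2 and C8a–CH2) on the face of the C-7 substituent and fixes C-4a. The substrate is the dioxolane-protected Δ4a(8a)-octalin 8, whose C-8 hydroxyl is cis to the C-7 hydroxyisopropyl group. Reductive opening of the derived C-8 ketone later releases the methyl and the trans fusion.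

Key step: step 6

Remarks and assumptions
- Numbering: C-2 ketal/ether carbon, C-4a methyl-bearing fusion carbon, C-7 side-chain carbon, C-8 carbinol/ketone carbon, C-8a fusion CH.
- The stereodescriptors of 8 and 11 were checked against the target: C-7 has the target configuration, and CH2, 8-OH and the side chain lie on one face. No correction is needed.
- Design change: the side-chain tertiary alcohol would compete with the C-2 carbinol in the O-arylation and, next to a C-8 ketone, could be lost by retro-aldol cleavage. It is therefore silylated in step 8, when it is the only free hydroxyl, and released last.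
- 3-Bromo-4-fluorobenzaldehyde, 2-allyl-4-bromophenol and MeTi(OiPr)3 (THF solution) are taken as catalogue compounds.

Step 1
Reactants: 1 7-methoxy-1-tetralone; 2 dimethyl carbonate
Product: 3 racemic β-keto ester
Conditions: NaH (2.2 equiv), THF, reflux; aq. HCl
Reagents that add atoms: none
Why: Crossed Claisen C-acylation of the ketone enolate at its only enolisable carbon, driven by formation of the stabilised sodium enolate of the product.

Step 2
Reactants: 3 racemic β-keto ester
Product: 4 cis-(1R,2R) hydroxy ester
Conditions: RuCl[(R,R)-TsDPEN](p-cymene) (1 mol %), HCO2H/Et3N (5:2), DMF, 40 °C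
Reagents that add atoms: none
Why: Noyori asymmetric transfer hydrogenation with dynamic kinetic resolution: the keto ester racemises through its enol faster than it is reduced, and the (R,R) catalyst, which gives R carbinols from aryl ketones, should reduce the 2R enantiomer to the cis-(1R,2R) hydroxy ester.

Step 3
Reactants: 4 cis-(1R,2R) hydroxy ester
Product: 5 cis aryl diol
Conditions: MeMgBr (5 equiv), THF, −20 → 20 °C; aq. NH4Cl
Reagents that add atoms: methylmagnesium bromide, C[Mg]Br
Why: Double Grignard addition to the ester after deprotonation of the hydroxyl; no stereocentre is touched, and excess reagent at low temperature should outrun enolisation and retro-aldol cleavage of the magnesium aldolate.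

Step 4
Reactants: 5 cis aryl diol
Product: 7 Birch diene diol, via dilithium dialkoxide 6 (not isolated)
Conditions: n-BuLi (2.1 equiv), THF, −78 °C; Li (6 equiv), NH3(l)/THF/t-BuOH, −78 → −33 °C; isoprene, then NH4Cl
Reagents that add atoms: none
Why: Birch reduction of the anisole ring leaves the donor-bearing carbons sp2, giving the enol ether C2=C3 and the tetrasubstituted alkene C4a=C8a; the benzylic oxygen is carried as its lithium alkoxide, which resists C–O hydrogenolysis, and lithium is destroyed before the protic quench.

Step 5
Reactants: 7 Birch diene diol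
Product: 8 dioxolane octalin cis-diol
Conditions: HOCH2CH2OH (10 equiv), PPTS (5 mol %), THF, 0 → 20 °C
Reagents that add atoms: ethylene glycol, OCCO
Why: Acid-catalysed addition of the diol to the enol ether with loss of methanol (transketalisation) gives the dioxolane without passing through the free β,γ-enone, so the alkene stays at C4a=C8a and the allylic C-8 alcohol is not ionised.

Step 6
Reactants: 8 dioxolane octalin cis-diol; 9 diiodomethane
Product: 11 propellane diol, via bis(ethylzinc) dialkoxide 10 (not isolated)
Conditions: Et2Zn (5 equiv), CH2I2 (8 equiv), CH2Cl2, −10 → 20 °C; aq. NH4Cl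
Reagents that add atoms: none
Why: Diethylzinc first converts both hydroxyls into ethylzinc alkoxides; the (iodomethyl)zinc carbenoid then binds the C-8 alkoxide and transfers CH2 to C4a=C8a through the butterfly transition state of the Simmons–Smith reaction, the closest precedent being the hydroxyl-directed cyclopropanation of cyclic allylic alcohols, ring-fusion octalinols included. The three-membered ring closes by a concerted suprafacial [2+1] addition in which C4a–CH2 and C8a–CH2 form on one face, giving a cis-fused [4.4.1]propellane. Both new stereocentres, C-4a and C-8a, are set by the C-8 alkoxide, which holds the carbenoid on its own face; this is the face of the C-7 side chain because step 2 made the two cis, and the side-chain alkoxide on the same face can only reinforce it. The step needs π-facial selectivity and sufficient reactivity at a tetrasubstituted alkene; intramolecular delivery from the neighbouring alkoxide supplies both, and this electron-rich alkene is the only one in the molecule. The dioxolane is a weaker donor than the zinc alkoxides and should survive the mildly Lewis-acidic medium at or below room temperature.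

Step 7
Reactants: 11 propellane diol
Product: 12 cyclopropyl ketone
Conditions: Dess–Martin periodinane (1.3 equiv), NaHCO3, CH2Cl2, 0 → 20 °C
Reagents that add atoms: none
Why: Dess–Martin oxidation of the secondary cyclopropyl carbinol; the tertiary alcohol cannot be oxidised, and the buffered neutral medium spares the ketal, the cyclopropane and the β-hydroxy ketone.

Step 8
Reactants: 12 cyclopropyl ketone
Product: 13 silylated cyclopropyl ketone
Conditions: TBSOTf (1.5 equiv), 2,6-lutidine (3 equiv), CH2Cl2, −78 → 0 °C
Reagents that add atoms: tert-butyldimethylsilyl trifluoromethanesulfonate, CC(C)(C)[Si](C)(C)OS(=O)(=O)C(F)(F)F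
Why: Silyl triflate silylation of the only remaining (tertiary) hydroxyl removes the retro-aldol liability beside the C-8 carbonyl and keeps this oxygen out of the later O-arylation.

Step 9
Reactants: 13 silylated cyclopropyl ketone
Product: 15 trans-decalone, via lithium enolate 14 (not isolated)
Conditions: Li (4 equiv), NH3(l)/THF, t-BuOH (1 equiv), −78 °C; isoprene, then solid NH4Cl
Reagents that add atoms: none
Why: Dissolving-metal cleavage of a conjugated cyclopropyl ketone: the ketyl opens the exocyclic C8a–CH2 bond, which overlaps with the carbonyl π system while C8a–C4a lies near its nodal plane, leaving CH3 on C-4a and the C8=C8a enolate; protonation at C-8a anti to the axial methyl gives the trans fusion, which is also the more stable arrangement with the C-7 group equatorial.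

Step 10
Reactants: 15 trans-decalone
Product: 17 deoxygenated ketal, via hydrazone 16 (not isolated)
Conditions: N2H4·H2O (20 equiv), AcOH (cat.), n-BuOH, 120 °C; concentrate; KOtBu, DMSO, 25 → 60 °C
Reagents that add atoms: none
Why: Wolff–Kishner reduction run as preformed hydrazone then KOtBu/DMSO: forming the hydrazone without strong base avoids β-elimination of the silyloxy group, the mild base stage spares the TBS ether and the dioxolane, and any epimerisation at C-7 or C-8a converges on the desired equatorial, trans-fused arrangement.

Step 11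
Reactants: 17 deoxygenated ketal
Product: 18 C-2 ketone
Conditions: PPTS (0.2 equiv), acetone/H2O (10:1), 55 °C
Reagents that add atoms: water, O
Why: Acid-catalysed ketal hydrolysis; the hindered tertiary TBS ether is stable to PPTS and no stereocentre lies α to the new carbonyl.

Step 12
Reactants: 18 C-2 ketone
Product: 19 C-2 tertiary alcohol
Conditions: MeTi(OiPr)3 (3 equiv), Et2O/hexane, 20 °C; aq. NH4Cl
Reagents that add atoms: methyltriisopropoxytitanium, C[Ti](OC(C)C)(OC(C)C)OC(C)C
Why: 1,2-Addition of a bulky methyltitanium reagent to the conformationally locked cyclohexanone: attack along the equatorial trajectory avoids the axial hydrogens on C-4 and C-8a, so methyl ends equatorial and the hydroxyl axial, on the face of H-8a and opposite the angular methyl, as the target requires.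

Step 13
Reactants: 19 C-2 tertiary alcohol; 20 3-bromo-4-fluorobenzaldehyde
Product: 22 aryl ether aldehyde, via potassium alkoxide 21 (not isolated)
Conditions: KH (1.3 equiv), THF, 0 → 20 °C; then 20 (1.3 equiv), THF/DMF, 0 → 20 °C
Reagents that add atoms: none
Why: SNAr (addition–elimination) of the tertiary potassium alkoxide at the fluoride para to the formyl group; fluoride leaves far faster than bromide, the C2–O bond is untouched so the carbinol configuration is retained, and preforming the alkoxide with KH keeps amide bases away from the aldehyde.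

Step 14
Reactants: 22 aryl ether aldehyde
Product: 24 allylic methyl carbonate, via bromomagnesium alkoxide 23 (not isolated)
Conditions: CH2=CHMgBr (1.2 equiv), THF, −78 °C; then ClCO2Me (1.5 equiv), −78 → 0 °C
Reagents that add atoms: vinylmagnesium bromide, C=C[Mg]Br; methyl chloroformate, COC(=O)Cl
Why: Grignard 1,2-addition to the aldehyde followed by in situ O-acylation of the alkoxide; the aryl bromide does not exchange with a vinyl Grignard at −78 °C, and the new carbinol centre (mixture of epimers) is removed in step 15.

Step 15
Reactants: 24 allylic methyl carbonate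
Product: 25 allyl aryl bromide
Conditions: Pd2(dba)3 (2.5 mol %), n-Bu3P (5 mol %), HCO2H/Et3N, THF, 20 °C
Reagents that add atoms: none
Why: Palladium-catalysed formate hydrogenolysis of an allylic carbonate (Tsuji–Trost-type π-allyl chemistry): the 1-arylallyl palladium formate loses CO2 and delivers hydride to the substituted benzylic terminus, giving the terminal alkene, and at room temperature this pathway should be much faster than oxidative addition into the hindered, electron-rich aryl bromide.

Step 16
Reactants: 26 2-allyl-4-bromophenol; 27 bis(pinacolato)diboron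
Product: 28 allylphenol boronate
Conditions: Pd(dppf)Cl2 (3 mol %), KOAc (3 equiv), 1,4-dioxane, 85 °C
Reagents that add atoms: none
Why: Miyaura borylation of the aryl bromide; the free phenol and the allyl group are tolerated under the weakly basic acetate conditions.

Step 17
Reactants: 25 allyl aryl bromide; 28 allylphenol boronate
Product: 29 silyl-protected target
Conditions: Pd(OAc)2 (5 mol %), SPhos (10 mol %), K3PO4 (3 equiv), toluene/H2O (10:1), 80 °C
Reagents that add atoms: none
Why: Suzuki–Miyaura coupling; a dialkylbiarylphosphine catalyst handles the bromide ortho to the bulky alkoxy group, the phenol couples as its phenoxide, and the biaryl bond forms without touching the stereocentres or either allyl group.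

Step 18
Reactants: 29 silyl-protected target
Product: 30 CNP0342687.1
Conditions: TBAF (5 equiv), THF, 50 °C; aq. NH4Cl
Reagents that add atoms: none
Why: Fluoride-mediated desilylation of the tertiary TBS ether; the tert-alkyl aryl ether, the phenol and the allyl groups are inert to fluoride, so no acid is needed at the end.

Compound list
1 | 7-methoxy-3,4-dihydronaphthalen-1(2H)-one (7-methoxy-1-tetralone) | COc1ccc2CCCC(=O)c2c1 | starting material
2 | dimethyl carbonate | COC(=O)OC | starting material
3 | methyl 7-methoxy-1-oxo-1,2,3,4-tetrahydronaphthalene-2-carboxylate (racemic, keto–enol mixture) | COC(=O)C1CCc2ccc(OC)cc2C1=O | intermediate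
4 | methyl (1R,2R)-1-hydroxy-7-methoxy-1,2,3,4-tetrahydronaphthalene-2-carboxylate (cis) | COc1ccc2c(c1)[C@H](O)[C@H](C(=O)OC)CC2 | intermediate
5 | (1R,2R)-2-(2-hydroxypropan-2-yl)-7-methoxy-1,2,3,4-tetrahydronaphthalen-1-ol (cis) | COc1ccc2c(c1)[C@H](O)[C@H](C(C)(C)O)CC2 | intermediate
6 | dilithium dialkoxide of 5 | COc1ccc2c(c1)[C@H]([O-])[C@H](C(C)(C)[O-])CC2.[Li+].[Li+] | intermediate (not isolated)
7 | (1R,2R)-2-(2-hydroxypropan-2-yl)-7-methoxy-1,2,3,4,5,8-hexahydronaphthalen-1-ol | COC1=CCC2=C(C1)[C@H](O)[C@H](C(C)(C)O)CC2 | intermediate
8 | (7'R,8'R)-7'-(2-hydroxypropan-2-yl)-3',4',5',6',7',8'-hexahydro-1'H-spiro[1,3-dioxolane-2,2'-naphthalen]-8'-ol; dioxolane at C-2, alkene C4a=C8a, 8-OH cis to the C-7 side chain | O1CCOC12CCC3=C(C2)[C@H](O)[C@H](C(C)(C)O)CC3 | intermediate (key-step precursor)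
9 | diiodomethane | ICI | starting material
10 | bis(ethylzinc) dialkoxide of 8 | O1CCOC12CCC3=C(C2)[C@H](O[Zn]CC)[C@H](C(C)(C)O[Zn]CC)CC3 | intermediate (not isolated)
11 | 4a,8a-methano-bridged decalin (tricyclo[4.4.1.0(1,6)]undecane core) with dioxolane at C-2, 8-OH and 7-(2-hydroxypropan-2-yl); CH2 bridge, 8-OH and C-7 side chain all on one face | O1CCOC12CC[C@]34CC[C@@H](C(C)(C)O)[C@@H](O)[C@]3(C4)C2 | intermediate (key-step product)
12 | 8-ketone of 11 (cyclopropyl ketone; CH2 bridge and C-7 side chain on one face) | O1CCOC12CC[C@]34CC[C@@H](C(C)(C)O)C(=O)[C@]3(C4)C2 | intermediate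
13 | tert-butyldimethylsilyl ether of 12 at the side-chain tertiary oxygen | O1CCOC12CC[C@]34CC[C@@H](C(C)(C)O[Si](C)(C)C(C)(C)C)C(=O)[C@]3(C4)C2 | intermediate
14 | lithium C8=C8a enolate of 15 (4a-methyl in place) | O1CCOC12CC[C@]3(C)CC[C@@H](C(C)(C)O[Si](C)(C)C(C)(C)C)C([O-])=C3C2.[Li+] | intermediate (not isolated)
15 | (4aS,7S,8aS) trans-fused 4a-methyldecalin-8-one with dioxolane at C-2 and equatorial 7-[2-(TBSO)propan-2-yl] cis to the 4a-methyl; H-8a trans to the methyl | O1CCOC12CC[C@]3(C)CC[C@@H](C(C)(C)O[Si](C)(C)C(C)(C)C)C(=O)[C@H]3C2 | intermediate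
16 | C-8 hydrazone of 15 | O1CCOC12CC[C@]3(C)CC[C@@H](C(C)(C)O[Si](C)(C)C(C)(C)C)C(=NN)[C@H]3C2 | intermediate (not isolated)
17 | (4aS,7R,8aS) trans-fused 4a-methyldecalin with dioxolane at C-2 and 7-[2-(TBSO)propan-2-yl] (C-8 now CH2) | O1CCOC12CC[C@]3(C)CC[C@@H](C(C)(C)O[Si](C)(C)C(C)(C)C)C[C@H]3C2 | intermediate
18 | (4aS,7R,8aS)-7-[2-(tert-butyldimethylsilyloxy)propan-2-yl]-4a-methyl-octahydronaphthalen-2(1H)-one (trans-fused) | O=C1CC[C@]2(C)CC[C@@H](C(C)(C)O[Si](C)(C)C(C)(C)C)C[C@H]2C1 | intermediate
19 | (2R,4aS,7R,8aS)-7-[2-(tert-butyldimethylsilyloxy)propan-2-yl]-2,4a-dimethyl-decahydronaphthalen-2-ol; 2-OH axial, cis to H-8a, trans to the 4a-methyl | O[C@]1(C)CC[C@]2(C)CC[C@@H](C(C)(C)O[Si](C)(C)C(C)(C)C)C[C@H]2C1 | intermediate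
20 | 3-bromo-4-fluorobenzaldehyde | O=Cc1ccc(F)c(Br)c1 | starting material
21 | potassium alkoxide of 19 | [K+].[O-][C@]1(C)CC[C@]2(C)CC[C@@H](C(C)(C)O[Si](C)(C)C(C)(C)C)C[C@H]2C1 | intermediate (not isolated)
22 | 3-bromo-4-[(2R,4aS,7R,8aS)-decalin-2-yloxy]benzaldehyde (decalin as in 19, ether at C-2) | O=Cc1ccc(O[C@]2(C)CC[C@]3(C)CC[C@@H](C(C)(C)O[Si](C)(C)C(C)(C)C)C[C@H]3C2)c(Br)c1 | intermediate
23 | bromomagnesium alkoxide of the vinyl carbinol from 22 (epimers at the carbinol carbon) | C=CC([O-])c1ccc(O[C@]2(C)CC[C@]3(C)CC[C@@H](C(C)(C)O[Si](C)(C)C(C)(C)C)C[C@H]3C2)c(Br)c1.[Mg+2].[Br-] | intermediate (not isolated)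
24 | methyl 1-[3-bromo-4-(decalin-2-yloxy)phenyl]prop-2-en-1-yl carbonate (decalin as in 19; epimers at the carbonate carbon) | C=CC(OC(=O)OC)c1ccc(O[C@]2(C)CC[C@]3(C)CC[C@@H](C(C)(C)O[Si](C)(C)C(C)(C)C)C[C@H]3C2)c(Br)c1 | intermediate
25 | 4-allyl-2-bromophenyl ether of 19 | C=CCc1ccc(O[C@]2(C)CC[C@]3(C)CC[C@@H](C(C)(C)O[Si](C)(C)C(C)(C)C)C[C@H]3C2)c(Br)c1 | intermediate
26 | 2-allyl-4-bromophenol | C=CCc1cc(Br)ccc1O | starting material
27 | bis(pinacolato)diboron | CC1(C)OB(B2OC(C)(C)C(C)(C)O2)OC1(C)C | starting material
28 | 2-allyl-4-(4,4,5,5-tetramethyl-1,3,2-dioxaborolan-2-yl)phenol | C=CCc1cc(B2OC(C)(C)C(C)(C)O2)ccc1O | intermediate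
29 | tert-butyldimethylsilyl ether of the target at the side-chain tertiary oxygen | C=CCc1ccc(O[C@]2(C)CC[C@]3(C)CC[C@@H](C(C)(C)O[Si](C)(C)C(C)(C)C)C[C@H]3C2)c(-c2ccc(O)c(CC=C)c2)c1 | intermediate
30 | CNP0342687.1: honokiol-type biaryl (5-allyl on the ether ring, 3'-allyl-4'-hydroxy on the other) whose 2-oxygen is bound to C-2 of the (2R,4aS,7R,8aS)-7-(2-hydroxypropan-2-yl)-2,4a-dimethyl-trans-decalin | C=CCc1ccc(O[C@]2(C)CC[C@]3(C)CC[C@@H](C(C)(C)O)C[C@H]3C2)c(-c2ccc(O)c(CC=C)c2)c1 | target

Total step count: 18. Longest linear sequence: 17 steps (steps 1–15, 17, 18) from 7-methoxy-1-tetralone; step 16 is a one-step side branch.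

Steps most likely to fail

Step 6 (key step). Methylene transfer to the hindered tetrasubstituted alkene may stall, or zinc iodide may open the dioxolane before the alkene is consumed. The fallback sets out from 8 and uses a free carbene in a basic medium that cannot harm the ketal: dichlorocarbene under phase-transfer conditions (CHCl3, 50% aq. NaOH, BnEt3NCl, 0–20 °C). It adds readily to tetrasubstituted alkenes and, for allylic alcohols, is expected to favour the hydroxyl face, giving the gem-dichlorocyclopropane diol F1. Dissolving-metal dechlorination (Na, NH3/THF, t-BuOH, −78 °C) then comes back to the route at 11.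

Step 10. Condensation of hydrazine with the doubly α-branched C-8 carbonyl may be too slow, so that azine formation or loss of silanol across C7–C(CH3)2 takes over under forcing conditions. The fallback sets out from 15 and is a Barton–McCombie deoxygenation. LiAlH4 (THF, 0 °C) should give the C-8 alcohol F2, with hydride expected to enter anti to the angular methyl; the configuration at C-8 is irrelevant. NaH/CS2 then MeI gives the S-methyl xanthate F3, and Bu3SnH/AIBN (toluene, 110 °C) comes back to the route at 17.

Step 13. Ipso attack by the hindered axial alkoxide may be slower than its reversible addition to the formyl group and the hydride-transfer reactions that follow, so that the aldehyde is consumed without ether formation. The fallback sets out from 19 and replaces addition–elimination by ligand coupling on iodine(III). Alkoxide 21 (from 19 and KH) is treated in toluene at 20–50 °C with (2-bromo-4-cyanophenyl)(2,4,6-trimethoxyphenyl)iodonium tosylate F4, itself made from 3-bromo-4-iodobenzonitrile with mCPBA and TsOH, then 1,3,5-trimethoxybenzene. The salt should transfer its electron-poor, ortho-substituted aryl group to oxygen and give the nitrile ether F5. DIBAL-H (toluene, −78 °C; aqueous Rochelle salt) then reduces the nitrile and comes back to the route at 22.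

Further compounds
F1 | step 6 | gem-dichloro analogue of 11 (CCl2 bridge across C4a–C8a on the face of the 8-OH and the C-7 side chain) | O1CCOC12CC[C@]34CC[C@@H](C(C)(C)O)[C@@H](O)[C@]3(C4(Cl)Cl)C2
F2 | step 10 | C-8 alcohol from 15 (8-OH axial, cis to the 4a-methyl) | O1CCOC12CC[C@]3(C)CC[C@@H](C(C)(C)O[Si](C)(C)C(C)(C)C)[C@@H](O)[C@H]3C2
F3 | step 10 | O-(C-8) S-methyl xanthate of F2 | O1CCOC12CC[C@]3(C)CC[C@@H](C(C)(C)O[Si](C)(C)C(C)(C)C)[C@@H](OC(=S)SC)[C@H]3C2
F4 | step 13 | (2-bromo-4-cyanophenyl)(2,4,6-trimethoxyphenyl)iodonium 4-methylbenzenesulfonate | N#Cc1ccc([I+]c2c(OC)cc(OC)cc2OC)c(Br)c1.Cc1ccc(cc1)S(=O)(=O)[O-]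
F5 | step 13 | 3-bromo-4-(decalin-2-yloxy)benzonitrile (nitrile analogue of 22) | N#Cc1ccc(O[C@]2(C)CC[C@]3(C)CC[C@@H](C(C)(C)O[Si](C)(C)C(C)(C)C)C[C@H]3C2)c(Br)c1
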